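The plan rests on opening the 14-membered carbocycle at its C7=C8 trisubstituted alkene, the ring bond flanked by two CH2CH2 spacers and remote from the stereocentres C1, C2 and C13. Both alkene carbons become carbonyl electrophiles (C7 aldehyde, C8 methyl ketone). A titanium-mediated reductive carbonyl coupling should then close the 14-membered ring and create the 7E alkene in one operation. Its substrate is an open-chain (1R,2S,13R) keto-aldehyde in which the α-methylene lactone is masked as a bis-silylated 2-methylene-1,4-diol and O13 is silylated. It is built from geranyl acetate by an Evans syn aldol (C1, C2), an alkyllithium–Weinreb amide union (C13–C14) and a CBS reduction (C13).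

Key step: step 20

Remark: atoms carry the numbers of the cembrane skeleton of the target (C1 bears the C15–C17 unit, O2 is the lactone oxygen, C16 the lactone carbonyl, C17 the exocyclic methylene, C18–C20 the methyls on C4, C8 and C12).
Remark: C13 is carried as the 13R alcohol, opposite to the 13S acetate of the target, because hydroxyl-directed epoxidation of the 13R alcohol should give the erythro epoxy alcohol and the final SN2 esterification inverts C13.
Remark: O16 carries TBDPS and O2/O13 carry TBS, and C7/C8 travel as dimethyl acetal and dioxolane, so that one mild acid treatment releases both carbonyl groups without loss of the primary allylic silyl ether.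
Remark: (2-ethoxy-2-oxoethyl)zinc bromide is taken as the commercial ether solution; it can equally be made from ethyl bromoacetate and zinc dust.

Step 1
Reactants: 1 geranyl acetate [(2E)-3,7-dimethylocta-2,6-dien-1-yl acetate]
Product: 3 (2E)-3-methyl-6-oxohex-2-en-1-yl acetate, via ozonide 2 (not isolated)
Conditions: O3 (1 equiv, Sudan Red 7B end point), CH2Cl2, −78 °C; then Me2S, −78 °C → rt
Reagents that add atoms: ozone, [O-][O+]=O
Why: Ozonolysis with reductive work-up; ozone attacks the electron-rich 6,7-alkene much faster than the 2,3-alkene deactivated by the allylic acetate, so one equivalent should cleave only the isopropylidene end and leave the 2E alkene (later C3=C4) untouched.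

Step 2
Reactants: 3 (2E)-3-methyl-6-oxohex-2-en-1-yl acetate
Product: 5 (2E)-6,6-dimethoxy-3-methylhex-2-en-1-ol, via acetal acetate 4 (not isolated)
Conditions: HC(OMe)3, pyridinium p-toluenesulfonate (cat.), MeOH, rt; then K2CO3 (0.3 equiv), rt
Reagents that add atoms: trimethyl orthoformate, COC(OC)OC; methanol, CO
Why: Acid-catalysed acetalisation with an orthoformate water scavenger, followed in the same pot by base-catalysed methanolysis (transesterification) of the allylic acetate, to which the acetal is inert.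

Step 3
Reactants: 5 (2E)-6,6-dimethoxy-3-methylhex-2-en-1-ol
Product: 6 (2E)-6,6-dimethoxy-3-methylhex-2-enal
Conditions: activated MnO2 (15 equiv), CH2Cl2, rt
Reagents that add atoms: none
Why: MnO2 oxidation is selective for allylic alcohols and should give the enal (C2 aldehyde) without touching the acetal or the alkene geometry.

Step 4
Reactants: 7 2-bromoprop-2-en-1-ol
Product: 8 [(2-bromoprop-2-en-1-yl)oxy](tert-butyl)diphenylsilane
Conditions: t-BuPh2SiCl, imidazole, CH2Cl2, 0 °C → rt
Reagents that add atoms: tert-butyl(chloro)diphenylsilane, CC(C)(C)[Si](Cl)(c1ccccc1)c1ccccc1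
Why: Standard silylation of a primary alcohol; TBDPS is chosen because this oxygen (O16) must outlast the acidic release of the carbonyl groups in step 19.

Step 5
Reactants: 8 [(2-bromoprop-2-en-1-yl)oxy](tert-butyl)diphenylsilane; 9 (2-ethoxy-2-oxoethyl)zinc bromide
Product: 10 ethyl 3-({[tert-butyl(diphenyl)silyl]oxy}methyl)but-3-enoate
Conditions: Pd(PPh3)4 (5 mol %), THF, 60 °C
Reagents that add atoms: none
Why: Palladium-catalysed Negishi-type cross-coupling of a Reformatsky zinc enolate with an alkenyl bromide, which gives the β,γ-unsaturated ester (C14, C1, C15–C17) directly and tolerates the allylic silyl ether.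

Step 6
Reactants: 10 ethyl 3-({[tert-butyl(diphenyl)silyl]oxy}methyl)but-3-enoate
Product: 11 3-({[tert-butyl(diphenyl)silyl]oxy}methyl)but-3-enoic acid
Conditions: LiOH·H2O, THF/H2O, 0 °C → rt; then 1 M HCl to pH 4, 0 °C
Reagents that add atoms: lithium hydroxide, [Li+].[OH-]
Why: Saponification of an unhindered ethyl ester at low temperature, where the deconjugated 1,1-disubstituted alkene should not migrate into conjugation and the TBDPS ether is stable.

Step 7
Reactants: 11 3-({[tert-butyl(diphenyl)silyl]oxy}methyl)but-3-enoic acid; 12 (4R)-4-benzyl-1,3-oxazolidin-2-one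
Product: 14 (4R)-4-benzyl-3-[3-({[tert-butyl(diphenyl)silyl]oxy}methyl)but-3-enoyl]-1,3-oxazolidin-2-one, via mixed pivalic anhydride 13 (not isolated)
Conditions: t-BuCOCl, Et3N, THF, −20 °C; then 12, LiCl, −20 °C → rt
Reagents that add atoms: none
Why: N-Acylation of the oxazolidinone through the mixed pivalic anhydride under LiCl/Et3N activation, a mild entry to Evans imides that avoids strong base and so avoids alkene migration.

Step 8
Reactants: 14 (4R)-4-benzyl-3-[3-({[tert-butyl(diphenyl)silyl]oxy}methyl)but-3-enoyl]-1,3-oxazolidin-2-one; 6 (2E)-6,6-dimethoxy-3-methylhex-2-enal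
Product: 17 (4R)-4-benzyl-3-[(2R,3S,4E)-2-(3-{[tert-butyl(diphenyl)silyl]oxy}prop-1-en-2-yl)-3-hydroxy-8,8-dimethoxy-5-methyloct-4-enoyl]-1,3-oxazolidin-2-one, via boron enolate 15 (not isolated), via boron aldolate 16 (not isolated)
Conditions: Bu2BOTf, i-Pr2NEt, CH2Cl2, −78 → 0 °C; then 6, −78 → 0 °C; then NaH2PO4/Na2HPO4 buffer (pH 7), MeOH, 30% H2O2, 0 °C
Reagents that add atoms: none
Why: Evans syn aldol reaction; the Z boron dienolate reacts at its α-carbon through a Zimmerman–Traxler chair whose face is fixed by the (R)-benzyl oxazolidinone, which should set C1 and C2 together with the syn relationship that corresponds to the trans lactone of the target, enals being good acceptors.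

Step 9
Reactants: 17 aldol adduct (free C2 hydroxyl)
Product: 18 (4R)-4-benzyl-3-[(2R,3S,4E)-3-{[tert-butyl(dimethyl)silyl]oxy}-2-(3-{[tert-butyl(diphenyl)silyl]oxy}prop-1-en-2-yl)-8,8-dimethoxy-5-methyloct-4-enoyl]-1,3-oxazolidin-2-one
Conditions: t-BuMe2SiOTf, 2,6-lutidine, CH2Cl2, −78 °C
Reagents that add atoms: tert-butyldimethylsilyl trifluoromethanesulfonate, CC(C)(C)[Si](C)(C)OS(=O)(=O)C(F)(F)F
Why: Silylation of the hindered secondary aldol hydroxyl with the silyl triflate at −78 °C, where the dimethyl acetal is not activated; the ether blocks retro-aldol cleavage in the next step.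

Step 10
Reactants: 18 O2-TBS aldol imide
Product: 19 (2S,3S,4E)-3-{[tert-butyl(dimethyl)silyl]oxy}-2-(3-{[tert-butyl(diphenyl)silyl]oxy}prop-1-en-2-yl)-8,8-dimethoxy-5-methyloct-4-en-1-ol
Conditions: LiBH4, MeOH (1 equiv), Et2O, 0 °C
Reagents that add atoms: none
Why: Reductive removal of the auxiliary with LiBH4 turns the imide carbonyl into the C14 primary alcohol and returns the oxazolidinone; C1 is not enolised under these conditions (its descriptor changes only because of the priority rules).

Step 11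
Reactants: 19 C14 primary alcohol
Product: 20 (2R,3S,4E)-3-{[tert-butyl(dimethyl)silyl]oxy}-2-(3-{[tert-butyl(diphenyl)silyl]oxy}prop-1-en-2-yl)-1-iodo-8,8-dimethoxy-5-methyloct-4-ene
Conditions: I2, PPh3, imidazole, CH2Cl2, 0 °C → rt
Reagents that add atoms: iodine, II
Why: Appel-type iodination converts the primary alcohol into the iodide by SN2 at C14 under imidazole-buffered conditions that spare the acetal and both silyl ethers.

Step 12
Reactants: 21 ethyl levulinate (ethyl 4-oxopentanoate)
Product: 22 ethyl 3-(2-methyl-1,3-dioxolan-2-yl)propanoate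
Conditions: HOCH2CH2OH, p-TsOH·H2O (cat.), toluene, reflux, Dean–Stark trap
Reagents that add atoms: ethane-1,2-diol, OCCO
Why: Acid-catalysed ketalisation with azeotropic removal of water masks the C8 ketone for the organometallic steps.

Step 13
Reactants: 22 ethyl 3-(2-methyl-1,3-dioxolan-2-yl)propanoate
Product: 23 3-(2-methyl-1,3-dioxolan-2-yl)propanal
Conditions: i-Bu2AlH (1.05 equiv), CH2Cl2, −78 °C; then MeOH, aq. KNaC4H4O6
Reagents that add atoms: none
Why: Partial ester reduction; at −78 °C the aluminium hemiacetal is stable and releases the aldehyde (C11) only on work-up.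

Step 14
Reactants: 23 3-(2-methyl-1,3-dioxolan-2-yl)propanal; 24 ethyl 2-(triphenyl-λ5-phosphanylidene)propanoate
Product: 25 ethyl (2E)-2-methyl-5-(2-methyl-1,3-dioxolan-2-yl)pent-2-enoate
Conditions: CH2Cl2, rt → 40 °C
Reagents that add atoms: none
Why: Wittig olefination with a stabilised α-methyl ylide, which should give the E trisubstituted enoate (the later C11=C12 alkene).

Step 15
Reactants: 25 ethyl (2E)-2-methyl-5-(2-methyl-1,3-dioxolan-2-yl)pent-2-enoate
Product: 26 (2E)-N-methoxy-N,2-dimethyl-5-(2-methyl-1,3-dioxolan-2-yl)pent-2-enamide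
Conditions: MeNH(OMe)·HCl, i-PrMgCl, THF, −20 → 0 °C
Reagents that add atoms: N,O-dimethylhydroxylamine hydrochloride, CNOC.Cl
Why: Direct aminolysis of the ester by the magnesium amide of N,O-dimethylhydroxylamine gives the Weinreb amide; the α-methyl group disfavours conjugate addition.

Step 16
Reactants: 20 C14 iodide; 26 (2E)-N-methoxy-N,2-dimethyl-5-(2-methyl-1,3-dioxolan-2-yl)pent-2-enamide
Product: 28 (4E,6S,7R,10E)-6-{[tert-butyl(dimethyl)silyl]oxy}-7-(3-{[tert-butyl(diphenyl)silyl]oxy}prop-1-en-2-yl)-1,1-dimethoxy-4,10-dimethyl-13-(2-methyl-1,3-dioxolan-2-yl)trideca-4,10-dien-9-one, via alkyllithium 27 (not isolated)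
Conditions: t-BuLi (2.1 equiv), Et2O, −78 °C; then 26, −78 → −20 °C; aq. NH4Cl
Reagents that add atoms: none
Why: Lithium–iodine exchange gives a primary alkyllithium (kept at −78 °C in ether, where oxygen-to-carbon silyl migration is slow, as with the common 3-silyloxy-2-methylpropyl lithium reagents) that adds once to the Weinreb amide through the chelated tetrahedral intermediate (Weinreb ketone synthesis), forming the C13–C14 bond and the 11E enone.

Step 17
Reactants: 28 C13 enone
Product: 29 (4E,6S,7R,9R,10E)-6-{[tert-butyl(dimethyl)silyl]oxy}-7-(3-{[tert-butyl(diphenyl)silyl]oxy}prop-1-en-2-yl)-1,1-dimethoxy-4,10-dimethyl-13-(2-methyl-1,3-dioxolan-2-yl)trideca-4,10-dien-9-ol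
Conditions: (S)-2-methyl-CBS-oxazaborolidine [(3aS)-1-methyl-3,3-diphenyltetrahydro-1H,3H-pyrrolo[1,2-c][1,3,2]oxazaborole] (0.5 equiv), catecholborane, toluene, −78 °C
Reagents that add atoms: none
Why: Corey–Bakshi–Shibata reduction; the (S)-oxazaborolidine binds the ketone with the α-methylalkenyl group as the large substituent and should deliver hydride to give the 13R allylic alcohol under catalyst control, while catecholborane at −78 °C leaves the alkenes and acetals alone.

Step 18
Reactants: 29 13R allylic alcohol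
Product: 30 (4E,6S,7R,9R,10E)-6,9-bis{[tert-butyl(dimethyl)silyl]oxy}-7-(3-{[tert-butyl(diphenyl)silyl]oxy}prop-1-en-2-yl)-1,1-dimethoxy-4,10-dimethyl-13-(2-methyl-1,3-dioxolan-2-yl)trideca-4,10-diene
Conditions: t-BuMe2SiOTf, 2,6-lutidine, CH2Cl2, −78 °C
Reagents that add atoms: tert-butyldimethylsilyl trifluoromethanesulfonate, CC(C)(C)[Si](C)(C)OS(=O)(=O)C(F)(F)F
Why: Silyl triflate silylation of the hindered secondary allylic alcohol completes the protection pattern (O2 and O13 as TBS, O16 as TBDPS).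

Step 19
Reactants: 30 tris-silyl ether with C7 dimethyl acetal and C8 dioxolane
Product: 31 (4E,6S,7R,9R,10E)-6,9-bis{[tert-butyl(dimethyl)silyl]oxy}-7-(3-{[tert-butyl(diphenyl)silyl]oxy}prop-1-en-2-yl)-4,10-dimethyl-14-oxopentadeca-4,10-dienal (C7 aldehyde, C8 methyl ketone)
Conditions: pyridinium p-toluenesulfonate (0.2 equiv), acetone/H2O (10:1), 40 °C
Reagents that add atoms: water, O
Why: Mild acid-catalysed acetal and ketal hydrolysis releases both carbonyl groups together; the secondary TBS ethers and the primary TBDPS ether should survive pyridinium tosylate in wet acetone.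

Step 20
Reactants: 31 tris-silylated keto-aldehyde
Product: 33 tert-butyl({2-[(1R,2S,3E,7E,11E,13R)-2,13-bis{[tert-butyl(dimethyl)silyl]oxy}-4,8,12-trimethylcyclotetradeca-3,7,11-trien-1-yl]prop-2-en-1-yl}oxy)diphenylsilane, via titanium pinacolate 32 (not isolated)
Conditions: TiCl3(DME)1.5 (12 equiv), Zn–Cu couple (40 equiv), DME, reflux 2 h; then 31 in DME by syringe pump over 30 h (final concentration about 3 mM), reflux 6 h more
Reagents that add atoms: none
Why: Low-valent titanium generated from TiCl3(DME)1.5 and Zn–Cu transfers single electrons to the C7 aldehyde and the C8 ketone, the two ketyl radicals couple on the titanium surface to a C7–C8 pinacolate, and at reflux this loses both oxygens to titanium to give the alkene (McMurry reaction). The closest precedent is the intramolecular titanium-induced keto-aldehyde coupling used to close 14-membered terpenoid rings. The 14-membered carbocycle closes end to end, the two carbonyl termini of one chain meeting on the metal under slow addition at high dilution so that cyclisation outruns dimerisation. No stereocentre is formed; the only new stereo-element is the C7=C8 geometry, and C1, C2 and C13 lie far from the reacting termini and carry no enolisable hydrogen. The step needs the 7E alkene: deoxygenation of the pinacolate is not stereospecific, but the isomer with C6 and C9 trans is expected to be the less strained one in a ring that already holds two E trisubstituted alkenes, and any 7Z isomer would be removed on AgNO3-impregnated silica. Silyl ethers and the isolated alkenes are inert to the reagent, which is why the lactone travels as the bis-silylated methylene diol.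

Step 21
Reactants: 33 tris-silylated macrocyclic triene
Product: 34 (1R,2S,13R)-cembra-3E,7E,11E,15(17)-tetraene-2,13,16-triol
Conditions: Bu4NF (5 equiv), THF, rt → 40 °C
Reagents that add atoms: none
Why: Fluoride-mediated cleavage of all three silyl ethers in one operation, driven by Si–F bond formation; no base-sensitive group is present at this stage.

Step 22
Reactants: 34 macrocyclic triol
Product: 37 (1R,2S,13R)-13-hydroxycembra-3E,7E,11E,15(17)-tetraen-16,2-olide, via hydroxy enal 35 (not isolated), via lactol 36 (not isolated)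
Conditions: TEMPO (2,2,6,6-tetramethylpiperidin-1-oxyl, 0.2 equiv), PhI(OAc)2 (2.5 equiv), CH2Cl2, rt
Reagents that add atoms: none
Why: Oxidative lactonisation; the oxoammonium oxidant is selective for the primary allylic alcohol over the two secondary ones, the enal is trapped by the neighbouring C2 hydroxyl as a lactol, and this is oxidised on to the trans α-methylene-γ-lactone while the C13 alcohol stays free.

Step 23
Reactants: 37 13R-hydroxy lactone
Product: 38 (1R,2S,11R,12R,13R)-11,12-epoxy-13-hydroxycembra-3E,7E,15(17)-trien-16,2-olide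
Conditions: VO(acac)2 (5 mol %), t-BuOOH (1.5 equiv, decane), CH2Cl2, 0 °C → rt
Reagents that add atoms: tert-butyl hydroperoxide, CC(C)(C)OO
Why: Vanadium-catalysed hydroxyl-directed epoxidation; the C13 vanadate delivers the peroxide only to the allylic C11=C12 alkene, and minimised A(1,2) strain with the C12 methyl should give the erythro epoxy alcohol, which is the epoxide geometry of the target (C12 reads R here only because of the priority rules), while the other alkenes and the electron-poor methylene lactone are left alone.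

Step 24
Reactants: 38 erythro epoxy alcohol
Product: 39 (1R,2S,11R,12S,13S)-13-acetoxy-11,12-epoxycembra-3E,7E,15(17)-trien-16,2-olide (CNP0146076.5)
Conditions: PPh3, diisopropyl azodicarboxylate, AcOH, toluene, 0 °C → rt
Reagents that add atoms: acetic acid, CC(=O)O
Why: Mitsunobu esterification; the alcohol is activated as an oxyphosphonium ion and displaced by acetate with SN2 inversion, turning the 13R alcohol into the 13S acetate of the target.

Compound list
1 | geranyl acetate, (2E)-3,7-dimethylocta-2,6-dien-1-yl acetate | CC(C)=CCC/C(C)=C/COC(C)=O | starting material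
2 | (2E)-5-(5,5-dimethyl-1,2,4-trioxolan-3-yl)-3-methylpent-2-en-1-yl acetate (ozonide) | CC1(C)OOC(CC/C(C)=C/COC(C)=O)O1 | intermediate
3 | (2E)-3-methyl-6-oxohex-2-en-1-yl acetate | O=CCC/C(C)=C/COC(C)=O | intermediate
4 | (2E)-6,6-dimethoxy-3-methylhex-2-en-1-yl acetate | COC(OC)CC/C(C)=C/COC(C)=O | intermediate
5 | (2E)-6,6-dimethoxy-3-methylhex-2-en-1-ol | COC(OC)CC/C(C)=C/CO | intermediate
6 | (2E)-6,6-dimethoxy-3-methylhex-2-enal | COC(OC)CC/C(C)=C/C=O | intermediate
7 | 2-bromoprop-2-en-1-ol | C=C(Br)CO | starting material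
8 | [(2-bromoprop-2-en-1-yl)oxy](tert-butyl)diphenylsilane | C=C(Br)CO[Si](c1ccccc1)(c1ccccc1)C(C)(C)C | intermediate
9 | (2-ethoxy-2-oxoethyl)zinc bromide | CCOC(=O)C[Zn]Br | starting material
10 | ethyl 3-({[tert-butyl(diphenyl)silyl]oxy}methyl)but-3-enoate | CCOC(=O)CC(=C)CO[Si](c1ccccc1)(c1ccccc1)C(C)(C)C | intermediate
11 | 3-({[tert-butyl(diphenyl)silyl]oxy}methyl)but-3-enoic acid | OC(=O)CC(=C)CO[Si](c1ccccc1)(c1ccccc1)C(C)(C)C | intermediate
12 | (4R)-4-benzyl-1,3-oxazolidin-2-one | O=C1N[C@H](Cc2ccccc2)CO1 | starting material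
13 | 3-({[tert-butyl(diphenyl)silyl]oxy}methyl)but-3-enoic 2,2-dimethylpropanoic anhydride | CC(C)(C)C(=O)OC(=O)CC(=C)CO[Si](c1ccccc1)(c1ccccc1)C(C)(C)C | intermediate
14 | (4R)-4-benzyl-3-[3-({[tert-butyl(diphenyl)silyl]oxy}methyl)but-3-enoyl]-1,3-oxazolidin-2-one | C=C(CO[Si](c1ccccc1)(c1ccccc1)C(C)(C)C)CC(=O)N1[C@H](Cc2ccccc2)COC1=O | intermediate
15 | (4R)-4-benzyl-3-[(1Z)-1-[(dibutylboranyl)oxy]-3-({[tert-butyl(diphenyl)silyl]oxy}methyl)buta-1,3-dien-1-yl]-1,3-oxazolidin-2-one (boron enolate) | CCCCB(CCCC)O/C(=C\C(=C)CO[Si](c1ccccc1)(c1ccccc1)C(C)(C)C)N1[C@H](Cc2ccccc2)COC1=O | intermediate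
16 | O-dibutylboranyl derivative of 17 (boron aldolate) | COC(OC)CC/C(C)=C/[C@H](OB(CCCC)CCCC)[C@@H](C(=C)CO[Si](c1ccccc1)(c1ccccc1)C(C)(C)C)C(=O)N1[C@H](Cc2ccccc2)COC1=O | intermediate
17 | (4R)-4-benzyl-3-[(2R,3S,4E)-2-(3-{[tert-butyl(diphenyl)silyl]oxy}prop-1-en-2-yl)-3-hydroxy-8,8-dimethoxy-5-methyloct-4-enoyl]-1,3-oxazolidin-2-one | COC(OC)CC/C(C)=C/[C@H](O)[C@@H](C(=C)CO[Si](c1ccccc1)(c1ccccc1)C(C)(C)C)C(=O)N1[C@H](Cc2ccccc2)COC1=O | intermediate
18 | (4R)-4-benzyl-3-[(2R,3S,4E)-3-{[tert-butyl(dimethyl)silyl]oxy}-2-(3-{[tert-butyl(diphenyl)silyl]oxy}prop-1-en-2-yl)-8,8-dimethoxy-5-methyloct-4-enoyl]-1,3-oxazolidin-2-one | COC(OC)CC/C(C)=C/[C@H](O[Si](C)(C)C(C)(C)C)[C@@H](C(=C)CO[Si](c1ccccc1)(c1ccccc1)C(C)(C)C)C(=O)N1[C@H](Cc2ccccc2)COC1=O | intermediate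
19 | (2S,3S,4E)-3-{[tert-butyl(dimethyl)silyl]oxy}-2-(3-{[tert-butyl(diphenyl)silyl]oxy}prop-1-en-2-yl)-8,8-dimethoxy-5-methyloct-4-en-1-ol | COC(OC)CC/C(C)=C/[C@H](O[Si](C)(C)C(C)(C)C)[C@@H](C(=C)CO[Si](c1ccccc1)(c1ccccc1)C(C)(C)C)CO | intermediate
20 | (2R,3S,4E)-3-{[tert-butyl(dimethyl)silyl]oxy}-2-(3-{[tert-butyl(diphenyl)silyl]oxy}prop-1-en-2-yl)-1-iodo-8,8-dimethoxy-5-methyloct-4-ene | COC(OC)CC/C(C)=C/[C@H](O[Si](C)(C)C(C)(C)C)[C@@H](C(=C)CO[Si](c1ccccc1)(c1ccccc1)C(C)(C)C)CI | intermediate
21 | ethyl levulinate (ethyl 4-oxopentanoate) | CCOC(=O)CCC(C)=O | starting material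
22 | ethyl 3-(2-methyl-1,3-dioxolan-2-yl)propanoate | CCOC(=O)CCC1(C)OCCO1 | intermediate
23 | 3-(2-methyl-1,3-dioxolan-2-yl)propanal | O=CCCC1(C)OCCO1 | intermediate
24 | ethyl 2-(triphenyl-λ5-phosphanylidene)propanoate | CCOC(=O)C(C)=P(c1ccccc1)(c1ccccc1)c1ccccc1 | starting material
25 | ethyl (2E)-2-methyl-5-(2-methyl-1,3-dioxolan-2-yl)pent-2-enoate | CCOC(=O)/C(C)=C/CCC1(C)OCCO1 | intermediate
26 | (2E)-N-methoxy-N,2-dimethyl-5-(2-methyl-1,3-dioxolan-2-yl)pent-2-enamide | CON(C)C(=O)/C(C)=C/CCC1(C)OCCO1 | intermediate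
27 | [(2R,3S,4E)-3-{[tert-butyl(dimethyl)silyl]oxy}-2-(3-{[tert-butyl(diphenyl)silyl]oxy}prop-1-en-2-yl)-8,8-dimethoxy-5-methyloct-4-en-1-yl]lithium | COC(OC)CC/C(C)=C/[C@H](O[Si](C)(C)C(C)(C)C)[C@@H](C(=C)CO[Si](c1ccccc1)(c1ccccc1)C(C)(C)C)C[Li] | intermediate
28 | (4E,6S,7R,10E)-6-{[tert-butyl(dimethyl)silyl]oxy}-7-(3-{[tert-butyl(diphenyl)silyl]oxy}prop-1-en-2-yl)-1,1-dimethoxy-4,10-dimethyl-13-(2-methyl-1,3-dioxolan-2-yl)trideca-4,10-dien-9-one | COC(OC)CC/C(C)=C/[C@H](O[Si](C)(C)C(C)(C)C)[C@@H](C(=C)CO[Si](c1ccccc1)(c1ccccc1)C(C)(C)C)CC(=O)/C(C)=C/CCC1(C)OCCO1 | intermediate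
29 | (4E,6S,7R,9R,10E)-6-{[tert-butyl(dimethyl)silyl]oxy}-7-(3-{[tert-butyl(diphenyl)silyl]oxy}prop-1-en-2-yl)-1,1-dimethoxy-4,10-dimethyl-13-(2-methyl-1,3-dioxolan-2-yl)trideca-4,10-dien-9-ol | COC(OC)CC/C(C)=C/[C@H](O[Si](C)(C)C(C)(C)C)[C@@H](C(=C)CO[Si](c1ccccc1)(c1ccccc1)C(C)(C)C)C[C@@H](O)/C(C)=C/CCC1(C)OCCO1 | intermediate
30 | (4E,6S,7R,9R,10E)-6,9-bis{[tert-butyl(dimethyl)silyl]oxy}-7-(3-{[tert-butyl(diphenyl)silyl]oxy}prop-1-en-2-yl)-1,1-dimethoxy-4,10-dimethyl-13-(2-methyl-1,3-dioxolan-2-yl)trideca-4,10-diene | COC(OC)CC/C(C)=C/[C@H](O[Si](C)(C)C(C)(C)C)[C@@H](C(=C)CO[Si](c1ccccc1)(c1ccccc1)C(C)(C)C)C[C@@H](O[Si](C)(C)C(C)(C)C)/C(C)=C/CCC1(C)OCCO1 | intermediate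
31 | (4E,6S,7R,9R,10E)-6,9-bis{[tert-butyl(dimethyl)silyl]oxy}-7-(3-{[tert-butyl(diphenyl)silyl]oxy}prop-1-en-2-yl)-4,10-dimethyl-14-oxopentadeca-4,10-dienal (precursor of the key step) | O=CCC/C(C)=C/[C@H](O[Si](C)(C)C(C)(C)C)[C@@H](C(=C)CO[Si](c1ccccc1)(c1ccccc1)C(C)(C)C)C[C@@H](O[Si](C)(C)C(C)(C)C)/C(C)=C/CCC(C)=O | intermediate
32 | titanium-bound C7–C8 pinacolate of the closed 14-membered ring (drawn as the diolate, mixture at C7 and C8) | C=C(CO[Si](c1ccccc1)(c1ccccc1)C(C)(C)C)[C@H]1C[C@@H](O[Si](C)(C)C(C)(C)C)/C(C)=C/CCC(C)([O-])C([O-])CC/C(C)=C/[C@@H]1O[Si](C)(C)C(C)(C)C | intermediate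
33 | tert-butyl({2-[(1R,2S,3E,7E,11E,13R)-2,13-bis{[tert-butyl(dimethyl)silyl]oxy}-4,8,12-trimethylcyclotetradeca-3,7,11-trien-1-yl]prop-2-en-1-yl}oxy)diphenylsilane (product of the key step) | C=C(CO[Si](c1ccccc1)(c1ccccc1)C(C)(C)C)[C@H]1C[C@@H](O[Si](C)(C)C(C)(C)C)/C(C)=C/CC/C(C)=C/CC/C(C)=C/[C@@H]1O[Si](C)(C)C(C)(C)C | intermediate
34 | (1R,2S,13R)-cembra-3E,7E,11E,15(17)-tetraene-2,13,16-triol | C=C(CO)[C@H]1C[C@@H](O)/C(C)=C/CC/C(C)=C/CC/C(C)=C/[C@@H]1O | intermediate
35 | (1R,2S,13R)-2,13-dihydroxycembra-3E,7E,11E,15(17)-tetraen-16-al | C=C(C=O)[C@H]1C[C@@H](O)/C(C)=C/CC/C(C)=C/CC/C(C)=C/[C@@H]1O | intermediate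
36 | (1R,2S,13R)-2,16-epoxycembra-3E,7E,11E,15(17)-tetraene-13,16-diol (lactol, either configuration at C16) | C=C1C(O)O[C@H]2/C=C(\C)CC/C=C(\C)CC/C=C(\C)[C@H](O)C[C@H]12 | intermediate
37 | (1R,2S,13R)-13-hydroxycembra-3E,7E,11E,15(17)-tetraen-16,2-olide | C=C1C(=O)O[C@H]2/C=C(\C)CC/C=C(\C)CC/C=C(\C)[C@H](O)C[C@H]12 | intermediate
38 | (1R,2S,11R,12R,13R)-11,12-epoxy-13-hydroxycembra-3E,7E,15(17)-trien-16,2-olide | C=C1C(=O)O[C@H]2/C=C(\C)CC/C=C(\C)CC[C@H]3O[C@]3(C)[C@H](O)C[C@H]12 | intermediate
39 | (1R,2S,11R,12S,13S)-13-acetoxy-11,12-epoxycembra-3E,7E,15(17)-trien-16,2-olide (CNP0146076.5) | C=C1C(=O)O[C@H]2/C=C(\C)CC/C=C(\C)CC[C@H]3O[C@]3(C)[C@@H](OC(C)=O)C[C@H]12 | target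

Total step count: 24 steps.
Longest linear sequence: 17 steps (from 7 to 39: steps 4–11 and 16–24). The geranyl acetate branch (steps 1–3) joins at step 8 and the levulinate branch (steps 12–15) joins at step 16.

Steps most likely to fail

Step 20 (ring closure). What may go wrong is intermolecular coupling to oligomers and loss of control over the alkene geometry during the non-stereospecific deoxygenation. The fallback sets out from 31 and returns at 33, splitting the ring closure into two stages. 31 is cyclised with the same titanium reagent at 25 °C without heating, which should stop at the macrocyclic 7,8-diols. The like-configured (7R,8R)-diol F1 (its 7S,8S counterpart serves equally) is separated from the unlike diols. It is converted with 1,1′-thiocarbonyldiimidazole (toluene, 100 °C) into the cyclic thiocarbonate F2. Fragmentation with 1,3-dimethyl-2-phenyl-1,3,2-diazaphospholidine (40 °C, Corey–Winter syn elimination) should then return 33 with the 7E geometry fixed by the diol configuration.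

Step 24 (inversion at C13). What may go wrong is elimination or participation of the neighbouring epoxide instead of SN2 displacement, since C13 is flanked by a fully substituted epoxide carbon and acetic acid is a weak Mitsunobu acid. The fallback sets out from 38 and returns at 39. The alcohol is first converted into its methanesulfonate F3 (MsCl, Et3N, CH2Cl2, −20 °C). This is displaced with CsOAc and 18-crown-6 in toluene at 80 °C, which should give the same inversion without an oxyphosphonium leaving group.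

Step 23 (epoxidation). What may go wrong is erosion of the facial selectivity by the conformation of the macrocycle. The fallback sets out from 37 and returns at 38 under reagent control instead of substrate direction: Ti(OiPr)4, D-(−)-diisopropyl tartrate, t-BuOOH, 4 Å molecular sieves, CH2Cl2, −20 °C (Sharpless asymmetric epoxidation). This tartrate is the matched partner of the 13R alcohol and should give the erythro epoxy alcohol; it makes no compound outside the list (F0).

Further compounds
F1 | step 20 | tert-butyl({2-[(1R,2S,3E,7R,8R,11E,13R)-2,13-bis{[tert-butyl(dimethyl)silyl]oxy}-7,8-dihydroxy-4,8,12-trimethylcyclotetradeca-3,11-dien-1-yl]prop-2-en-1-yl}oxy)diphenylsilane | C=C(CO[Si](c1ccccc1)(c1ccccc1)C(C)(C)C)[C@H]1C[C@@H](O[Si](C)(C)C(C)(C)C)/C(C)=C/CC[C@@](C)(O)[C@H](O)CC/C(C)=C/[C@@H]1O[Si](C)(C)C(C)(C)C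
F2 | step 20 | cyclic 7,8-thiocarbonate (1,3-dioxolane-2-thione) of F1 | C=C(CO[Si](c1ccccc1)(c1ccccc1)C(C)(C)C)[C@H]1C[C@@H](O[Si](C)(C)C(C)(C)C)/C(C)=C/CC[C@@]2(C)OC(=S)O[C@@H]2CC/C(C)=C/[C@@H]1O[Si](C)(C)C(C)(C)C
F3 | step 24 | (1R,2S,11R,12S,13R)-11,12-epoxy-13-[(methanesulfonyl)oxy]cembra-3E,7E,15(17)-trien-16,2-olide | C=C1C(=O)O[C@H]2/C=C(\C)CC/C=C(\C)CC[C@H]3O[C@]3(C)[C@H](OS(C)(=O)=O)C[C@H]12
F0 | step 23 | none | none
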